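**Plan**
- Retrosynthesis: the three methoxymethyl ethers are cut first; then, together, the C2–C1' bond between ring C and ring B and the C3–O bond, leading back to a 6-geranyl-5,7-bis(methoxymethoxy)chromone and an aryl bromide; then the C6–C1'' bond to (E)-geranyl bromide and the C6–I bond, back to 5,7-dihydroxychromone.
- Enabling feature: in the chromone, C2 of ring C is the β-carbon of the vinylogous ester O1–C2=C3–C4=O. Aryl transfer to C2 leaves an enolate across C3–C4, which is kept as its enol silane and oxidised at C3, so one operation gives the C2–aryl bond, both stereocentres and the 3-hydroxyl.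
- Forward order: rings A and C are bought as the chromone; the geranyl chain is joined at C6 (iodination ortho to the free 5-OH, tin for iodine, Stille allylation); ring B is joined at C2 in the key step; acid then removes the acetals.
- Stereochemistry: C2 from the (S)-binap–rhodium catalyst; C3 from C2 (oxidant anti to the aryl group, 2,3-trans); the E alkene comes with geranyl bromide and is never broken.

Key step: step 7

Remark: the three starting materials are taken as purchased, and dimethyldioxirane is used as a titrated solution in acetone.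

**Step 1**
Reactants: 1 5,7-dihydroxy-4H-chromen-4-one
Product: 2 5-hydroxy-7-(methoxymethoxy)-4H-chromen-4-one
Conditions: MOMCl (1.1 equiv), K2CO3, acetone, 0 °C to rt
Reagents that add atoms: chloromethyl methyl ether COCCl
Why: Williamson-type O-alkylation in which only the free, more acidic 7-OH reacts, because the 5-OH is held in a hydrogen bond to the C4 carbonyl.

**Step 2**
Reactants: 2 5-hydroxy-7-(methoxymethoxy)-4H-chromen-4-one
Product: 3 5-hydroxy-6-iodo-7-(methoxymethoxy)-4H-chromen-4-one
Conditions: BnMe3N·ICl2 (1.0 equiv), CaCO3, CH2Cl2–MeOH, rt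
Reagents that add atoms: benzyltrimethylammonium dichloroiodate C[N+](C)(C)Cc1ccccc1.Cl[I-]Cl
Why: Electrophilic aromatic iodination directed ortho to the free 5-hydroxyl (C6), a site selectivity with close precedent on 5-hydroxy-7-alkoxyflavones, while CaCO3 takes up the HCl so that the acetal survives and ring A reacts far faster than C3 of the pyranone.

**Step 3**
Reactants: 3 5-hydroxy-6-iodo-7-(methoxymethoxy)-4H-chromen-4-one
Product: 4 6-iodo-5,7-bis(methoxymethoxy)-4H-chromen-4-one
Conditions: NaH, MOMCl, DMF, 0 °C to rt
Reagents that add atoms: chloromethyl methyl ether COCCl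
Why: O-alkylation of the sodium phenoxide, the strong base breaking the chelate so that the hindered 5-OH is capped by the small chloromethyl ether.

**Step 4**
Reactants: 4 6-iodo-5,7-bis(methoxymethoxy)-4H-chromen-4-one
Product: 5 5,7-bis(methoxymethoxy)-6-(trimethylstannyl)-4H-chromen-4-one
Conditions: Me3SnSnMe3 (1.2 equiv), Pd(PPh3)4 (5 mol%), toluene, 100 °C
Reagents that add atoms: hexamethyldistannane C[Sn](C)(C)[Sn](C)(C)C
Why: Palladium-catalysed stannylation of an aryl iodide with a distannane (oxidative addition, tin transfer, reductive elimination) under neutral conditions that leave the base-sensitive pyranone untouched.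

**Step 5**
Reactants: 5 5,7-bis(methoxymethoxy)-6-(trimethylstannyl)-4H-chromen-4-one; 6 (E)-geranyl bromide
Product: 7 6-[(2E)-3,7-dimethylocta-2,6-dien-1-yl]-5,7-bis(methoxymethoxy)-4H-chromen-4-one
Conditions: Pd2(dba)3 (2.5 mol%), AsPh3 (20 mol%), THF, 55 °C
Reagents that add atoms: none
Why: Stille coupling of an arylstannane with an allylic bromide, in which oxidative addition of 6 gives a syn π-allyl palladium complex that keeps the E geometry (syn–anti exchange would need the tertiary σ-allyl form) and reductive elimination at the unsubstituted allyl terminus gives the linear geranyl arene.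

**Step 6**
Reactants: 8 5-bromo-2-methoxyphenol
Product: 9 4-bromo-1-methoxy-2-(methoxymethoxy)benzene
Conditions: NaH, MOMCl, THF–DMF, 0 °C to rt
Reagents that add atoms: chloromethyl methyl ether COCCl
Why: O-alkylation of the sodium phenoxide, giving the same acid-labile acetal as on ring A so that one final operation frees all phenols.

**Step 7**
Reactants: 7 6-[(2E)-3,7-dimethylocta-2,6-dien-1-yl]-5,7-bis(methoxymethoxy)-4H-chromen-4-one; 9 4-bromo-1-methoxy-2-(methoxymethoxy)benzene
Product: 14 (2R,3R)-6-[(2E)-3,7-dimethylocta-2,6-dien-1-yl]-3-hydroxy-2-[4-methoxy-3-(methoxymethoxy)phenyl]-5,7-bis(methoxymethoxy)-2,3-dihydro-4H-chromen-4-one, via aryllithium 10 (not isolated), via arylzinc chloride 11 (not isolated), via enol silane 12 (not isolated), via silyloxy epoxide 13 (not isolated)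
Conditions: 9 (1.6 equiv), n-BuLi, THF, −78 °C; ZnCl2, −78 to 20 °C; add to 7, [RhCl((S)-binap)]2 (2.5 mol%), Me3SiCl (1.6 equiv), THF, 20 °C; filtration through Et3N-deactivated Florisil (pentane); dimethyldioxirane (1.0 equiv, acetone), CH2Cl2, −78 °C; citric acid, MeOH, 0 °C
Reagents that add atoms: dimethyldioxirane CC1(C)OO1 (the oxygen on C3 of 14); held only in the intermediates: n-butyllithium [Li]CCCC (Li of 10), zinc dichloride [Zn+2].[Cl-].[Cl-] (ZnCl of 11), chlorotrimethylsilane C[Si](C)(C)Cl (Me3Si of 12 and 13)
Why: Proposed new method: the aryl group passes from zinc in 11 to monovalent rhodium, the aryl–rhodium bond adds across C2=C3 of 7 with aryl going to C2, and Me3SiCl silylates the resulting oxa-π-allyl rhodium enolate at once, which returns the rhodium chloride, gives ZnCl2 and enol silane 12 and leaves no free enolate that could open ring C by β-elimination of the O1 phenoxide; dimethyldioxirane then epoxidises C3=C4 of 12 and mild methanolysis of silyloxy epoxide 13 gives the ketol. The closest known reaction types are the rhodium/binap-catalysed asymmetric 1,4-addition of arylzinc chlorides with Me3SiCl to 4-quinolones and 2,3-dihydro-4-pyridones, the rhodium-catalysed asymmetric 1,4-addition of arylboronic acids to chromones, and the Rubottom oxidation of enol silanes; what is new is their union on a chromone, with the enol silane used instead of being hydrolysed. No ring of the target is closed; the only ring made is the transient oxirane of 13, closed by concerted oxygen-atom transfer to the C3=C4 bond. C2 is set by the catalyst, the (S)-binap ligand being expected by the facial model established for cyclohex-2-enone to give 2S in 12 (the arrangement that becomes 2R in 14), and C3 is set by C2, the oxidant approaching the face anti to the C2 aryl group so that the 3-hydroxyl ends trans, which is also the more stable diequatorial isomer. The step needs 1,4-addition at C2, secured by the vinylogous ester O1–C2=C3–C4=O whose carbonyl is deactivated by O1 and the ring A donors, and it needs oxidation of the enol silane before the two trisubstituted alkenes of the geranyl chain, secured by the much greater electron richness of the ring A-conjugated, doubly oxygen-substituted C3=C4 bond at −78 °C with one equivalent of oxidant.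

**Step 8**
Reactants: 14 (2R,3R)-6-[(2E)-3,7-dimethylocta-2,6-dien-1-yl]-3-hydroxy-2-[4-methoxy-3-(methoxymethoxy)phenyl]-5,7-bis(methoxymethoxy)-2,3-dihydro-4H-chromen-4-one
Product: 15 4'-O-methyldiplacol
Conditions: aq. HCl (3 M), MeOH, 40 °C
Reagents that add atoms: none
Why: Acid-catalysed transacetalisation of the three methoxymethyl ethers to dimethoxymethane, under which the 2,3-trans ketol is configurationally stable (C2 and C3 epimerise only under base) and the mild temperature should keep the geranyl alkenes from cyclising onto the flanking phenols.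

**Compound list**
1 | 5,7-dihydroxy-4H-chromen-4-one | O=c1ccoc2cc(O)cc(O)c12 | starting material
2 | 5-hydroxy-7-(methoxymethoxy)-4H-chromen-4-one | O=c1ccoc2cc(OCOC)cc(O)c12 | intermediate
3 | 5-hydroxy-6-iodo-7-(methoxymethoxy)-4H-chromen-4-one | O=c1ccoc2cc(OCOC)c(I)c(O)c12 | intermediate
4 | 6-iodo-5,7-bis(methoxymethoxy)-4H-chromen-4-one | O=c1ccoc2cc(OCOC)c(I)c(OCOC)c12 | intermediate
5 | 5,7-bis(methoxymethoxy)-6-(trimethylstannyl)-4H-chromen-4-one | O=c1ccoc2cc(OCOC)c([Sn](C)(C)C)c(OCOC)c12 | intermediate
6 | (E)-geranyl bromide, (2E)-1-bromo-3,7-dimethylocta-2,6-diene | BrC/C=C(\C)CCC=C(C)C | starting material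
7 | 6-[(2E)-3,7-dimethylocta-2,6-dien-1-yl]-5,7-bis(methoxymethoxy)-4H-chromen-4-one | O=c1ccoc2cc(OCOC)c(C/C=C(\C)CCC=C(C)C)c(OCOC)c12 | intermediate
8 | 5-bromo-2-methoxyphenol | COc1ccc(Br)cc1O | starting material
9 | 4-bromo-1-methoxy-2-(methoxymethoxy)benzene | COc1ccc(Br)cc1OCOC | intermediate
10 | [4-methoxy-3-(methoxymethoxy)phenyl]lithium (formed in the flask) | COc1ccc([Li])cc1OCOC | intermediate
11 | chloro[4-methoxy-3-(methoxymethoxy)phenyl]zinc (formed in the flask) | COc1ccc([Zn]Cl)cc1OCOC | intermediate
12 | (2S)-6-[(2E)-3,7-dimethylocta-2,6-dien-1-yl]-2-[4-methoxy-3-(methoxymethoxy)phenyl]-5,7-bis(methoxymethoxy)-4-(trimethylsilyloxy)-2H-chromene (enol silane, formed in the flask) | COc1ccc([C@H]2Oc3cc(OCOC)c(C/C=C(\C)CCC=C(C)C)c(OCOC)c3C(O[Si](C)(C)C)=C2)cc1OCOC | intermediate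
13 | 3,4-epoxide of 12, oxirane oxygen anti to the C2 aryl group, trimethylsilyloxy on C4 (formed in the flask) | COc1ccc([C@H]2Oc3cc(OCOC)c(C/C=C(\C)CCC=C(C)C)c(OCOC)c3[C@]4(O[Si](C)(C)C)O[C@H]24)cc1OCOC | intermediate
14 | (2R,3R)-6-[(2E)-3,7-dimethylocta-2,6-dien-1-yl]-3-hydroxy-2-[4-methoxy-3-(methoxymethoxy)phenyl]-5,7-bis(methoxymethoxy)-2,3-dihydro-4H-chromen-4-one | COc1ccc([C@H]2Oc3cc(OCOC)c(C/C=C(\C)CCC=C(C)C)c(OCOC)c3C(=O)[C@@H]2O)cc1OCOC | intermediate
15 | 4'-O-methyldiplacol, (2R,3R)-6-[(2E)-3,7-dimethylocta-2,6-dien-1-yl]-3,5,7-trihydroxy-2-(3-hydroxy-4-methoxyphenyl)-2,3-dihydro-4H-chromen-4-one | COc1ccc([C@H]2Oc3cc(O)c(C/C=C(\C)CCC=C(C)C)c(O)c3C(=O)[C@@H]2O)cc1O | target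

**Count and risks**
Total step count: 8. Longest linear sequence: 7 steps (steps 1 to 5, 7 and 8, from 5,7-dihydroxychromone); step 6 is the side branch.

Steps most likely to fail:

1. Step 7 (the labelled step). Aryl transfer to the donor-rich chromone may be slow, the enol silane may hydrolyse before it is oxidised, or the oxidant may attack the geranyl alkenes. The fallback uses known chemistry, sets out from 7 and 9 and returns at 14. Compound 9 is converted (n-BuLi, THF, −78 °C; B(OiPr)3; aqueous NH4Cl) into [4-methoxy-3-(methoxymethoxy)phenyl]boronic acid F1. Asymmetric 1,4-addition of F1 to 7 under a catalyst already proven on chromones (Pd(OCOCF3)2 with a chiral tert-butyl pyridine–oxazoline ligand in aqueous 1,2-dichloroethane, or a rhodium–chiral diene catalyst, the ligand antipode chosen for 2S) gives the (2S)-flavanone F2. Deprotonation with KN(SiMe3)2 in THF at −78 °C and oxidation of the enolate with 2-(phenylsulfonyl)-3-phenyloxaziridine, which leaves isolated alkenes alone and enters anti to the aryl group, then gives 14.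

2. Step 5. Tin-to-palladium transfer at the doubly ortho-substituted aryl carbon may be slow, so that protodestannylation, methyl transfer or diene formation from the allylpalladium complex take over. The fallback sets out from 4 and returns at 7 without the stannane. Zinc powder with LiCl in THF (25 to 50 °C) inserts into the C–I bond of 4 to give the arylzinc iodide F3, whose faster transmetalation allows a Pd(PPh3)4-catalysed Negishi allylation with 6, again through the geometry-retaining π-allyl complex.

3. Step 8. Protic acid may cyclise the geranyl chain onto O5 or O7, or released formaldehyde equivalents may be captured at C8 of the freed phloroglucinol ring. The fallback sets out from 14 and returns at 15 without free acid. Me3SiOTf and 2,2'-bipyridyl in CH2Cl2 at 0 °C exchange the aryl methoxymethyl groups for silyl groups and silylate the 3-OH, giving the tetrakis(trimethylsilyl) ether F4. Neutral hydrolysis (water–THF, or KF in MeOH buffered with AcOH) then gives 15.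

**Further compounds**
F1 | step 7 | [4-methoxy-3-(methoxymethoxy)phenyl]boronic acid | COc1ccc(B(O)O)cc1OCOC
F2 | step 7 | (2S)-6-[(2E)-3,7-dimethylocta-2,6-dien-1-yl]-2-[4-methoxy-3-(methoxymethoxy)phenyl]-5,7-bis(methoxymethoxy)-2,3-dihydro-4H-chromen-4-one | COc1ccc([C@H]2Oc3cc(OCOC)c(C/C=C(\C)CCC=C(C)C)c(OCOC)c3C(=O)C2)cc1OCOC
F3 | step 5 | [5,7-bis(methoxymethoxy)-4-oxo-4H-chromen-6-yl]zinc iodide | O=c1ccoc2cc(OCOC)c([Zn]I)c(OCOC)c12
F4 | step 8 | (2R,3R)-6-[(2E)-3,7-dimethylocta-2,6-dien-1-yl]-2-[4-methoxy-3-(trimethylsilyloxy)phenyl]-3,5,7-tris(trimethylsilyloxy)-2,3-dihydro-4H-chromen-4-one | COc1ccc([C@H]2Oc3cc(O[Si](C)(C)C)c(C/C=C(\C)CCC=C(C)C)c(O[Si](C)(C)C)c3C(=O)[C@@H]2O[Si](C)(C)C)cc1O[Si](C)(C)C
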